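The dihydropyran (C10, C11, O12, C13, C18, C19) is a masked 1,5-dialdehyde, and its C10–C19 bond also belongs to the oxepane (C6, C7, O8, C9, C10, C19, C20). Cutting this one bond as a retro-Michael step unravels both heterocycles to a monocyclic cyclopropane. Forward, amine catalysis joins C10, the α-carbon of the C11 aldehyde, to C19, the β-carbon of the C13 enal. One operation closes the oxepane, sets C19 and delivers the dialdehyde that folds into the dihydropyran. The precursor is a cyclopropane carrying a 3-oxopropyl ether arm on C7 and an E-enal arm on C20, cis to each other, and a ketal-masked C22–C25 chain trans to the enal.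

Key step: step 12

Remarks
- Atom labels (C5, O8, C19 ...) give the position of the heavy atom in the target SMILES and are kept for every intermediate.
- Assumption: the SMILES is read literally, so C19 and C22 are trans on the cyclopropane and the cycloheptane is a trans-fused bicyclo[5.1.0]octane; this strain is met only in step 16.
- Structure check: in the key-step precursor and product, C6, C19, C20 and C21 map onto the target unchanged. C10 of the product is a labile centre that disappears in step 13.
- Protecting group at C5: O4 is carried as a TBDPS ether, not as the acetate. An ester there could migrate to free O8 (scrambling C6), would be enolised in step 14, and would fall to iBu2AlH in step 18 anyway.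
- Order of arm installation: O8 is alkylated while C19 is only a vinyl group. A free C7 hydroxyl would close onto a C19 aldehyde (lactol) or onto the enal (5-exo oxa-Michael addition).

Step 1
Reactants: 1 5-hexen-2-one
Product: 2 2-(but-3-en-1-yl)-2-methyl-1,3-dioxolane
Conditions: HOCH2CH2OH, pTsOH·H2O (cat.), toluene, Dean–Stark, reflux
Reagents that add atoms: ethylene glycol, OCCO
Why: Acid-catalysed ketalisation driven by azeotropic removal of water masks the C24 ketone against the hydride, ylide and amide-base steps that follow, and no stereocentre is involved.

Step 2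
Reactants: 2 2-(but-3-en-1-yl)-2-methyl-1,3-dioxolane; 3 (E)-crotonaldehyde
Product: 4 (E)-5-(2-methyl-1,3-dioxolan-2-yl)pent-2-enal
Conditions: second-generation Hoveyda–Grubbs catalyst (2 mol %), 3 (4 equiv), CH2Cl2, 40 °C
Reagents that add atoms: crotonaldehyde (3), C/C=C/C=O
Why: Olefin cross-metathesis between a reactive terminal alkene and an excess of an electron-poor enal favours the cross product over homodimers and gives the E-enal under thermodynamic control.

Step 3
Reactants: 4 (E)-5-(2-methyl-1,3-dioxolan-2-yl)pent-2-enal; 5 diethyl bromomalonate
Product: 6 diethyl (2R,3R)-2-formyl-3-[2-(2-methyl-1,3-dioxolan-2-yl)ethyl]cyclopropane-1,1-dicarboxylate (C19 formyl trans to the C22 chain)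
Conditions: (S)-α,α-diphenylprolinol trimethylsilyl ether (20 mol %), 2,6-lutidine (1.1 equiv), CH2Cl2, 0 °C
Reagents that add atoms: diethyl bromomalonate (5), CCOC(=O)C(Br)C(=O)OCC
Why: Organocatalytic Michael-initiated ring closure: the bromomalonate carbanion (C6) adds to C21 on the face of the s-trans E-iminium ion that the CPh2(OSiMe3) group leaves open, and the enamine so formed displaces bromide through C20, which sets C21 and C20 in the absolute sense required and places the C19 formyl group trans to the C22 chain.

Step 4
Reactants: 6 cyclopropane aldehyde diester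
Product: 7 diethyl 2-ethenyl-3-[2-(2-methyl-1,3-dioxolan-2-yl)ethyl]cyclopropane-1,1-dicarboxylate (vinyl trans to the chain; C20 and C21 as in 6)
Conditions: Ph3PCH3Br, KN(SiMe3)2, THF, 0 °C; then 6, −78 → 0 °C
Reagents that add atoms: methyltriphenylphosphonium bromide, C[P+](c1ccccc1)(c1ccccc1)c1ccccc1.[Br-]
Why: Wittig methylenation, in which carbonyl addition at −78 °C outruns deprotonation at C20 (the path to base-induced ring opening), turns C19 into a vinyl group that is blind to hydride and base and later serves as the metathesis handle, C20 and C21 being untouched.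

Step 5
Reactants: 7 vinylcyclopropane diester
Product: 8 {2-ethenyl-3-[2-(2-methyl-1,3-dioxolan-2-yl)ethyl]cyclopropane-1,1-diyl}dimethanol (C20 and C21 as in 6)
Conditions: LiAlH4, THF, 0 °C; H2O quench
Reagents that add atoms: none
Why: Exhaustive LiAlH4 reduction of a malonate to the 1,3-diol is routine and leaves the ketal, the alkene and the no longer acceptor-activated cyclopropane alone.

Step 6
Reactants: 8 vinylcyclopropane diol
Product: 9 iodo ether, a 3-oxabicyclo[3.1.0]hexane built from C6, C7, O8, C19, C20 and the apex C21; CH2I on C19, free C5H2OH on the bridgehead C6, C22 chain exo on C21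
Conditions: NIS, MeCN, 0 °C, dark
Reagents that add atoms: N-iodosuccinimide, O=C1CCC(=O)N1I
Why: Iodoetherification (5-exo-trig): only the hydroxymethyl group cis to the vinyl group can reach the iodonium ion, so ring geometry alone tells C7 from C5 and thereby creates the C6 stereocentre, while the C19 centre formed here is erased again in step 8.

Step 7
Reactants: 9 iodo ether alcohol
Product: 10 TBDPS ether of 9 (silyl group on O4)
Conditions: TBDPSCl, imidazole, DMF, rt
Reagents that add atoms: tert-butyl(chloro)diphenylsilane, CC(C)(C)[Si](Cl)(c1ccccc1)c1ccccc1
Why: Standard silylation of the only free hydroxyl group installs a base-, hydride- and acid-tolerant ether that, unlike an ester, does not wander to O8.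

Step 8
Reactants: 10 silylated iodo ether
Product: 11 cyclopropane with C5H2OTBDPS (cis to the C22 chain) and C7H2OH (cis to the vinyl group) on C6, vinyl on C20, ketal chain on C21
Conditions: Zn dust, aqueous EtOH, reflux
Reagents that add atoms: none
Why: Zinc-mediated reductive elimination of a β-iodo ether (Boord-type fragmentation, as in the Vasella reaction) regenerates the vinyl group and releases O8 as the single free hydroxyl group under neutral conditions.

Step 9
Reactants: 11 mono-silylated vinylcyclopropane diol; 12 acrylonitrile
Product: 13 2-cyanoethyl ether of 11 (C7–O8–C9H2–C10H2–C11≡N)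
Conditions: 12 (5 equiv), KOtBu (10 mol %), THF, 0 °C → rt; AcOH quench
Reagents that add atoms: acrylonitrile (12), C=CC#N
Why: Base-catalysed oxa-Michael addition to acrylonitrile (cyanoethylation) works with a catalytic amount of alkoxide even on neopentyl-type alcohols, needs no alkyl halide prone to elimination and brings in C9–C11 at the aldehyde-precursor level.

Step 10
Reactants: 13 cyanoethyl ether
Product: 14 3-oxopropyl ether (C7–O8–C9H2–C10H2–C11HO), vinyl group still on C20
Conditions: iBu2AlH (1.2 equiv), toluene, −78 °C; then dilute aqueous tartaric acid, 0 °C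
Reagents that add atoms: water, O
Why: iBu2AlH transfers one hydride to a nitrile and the aldehyde is released only on hydrolytic work-up, so over-reduction is excluded and the silyl ether, ketal and alkene are untouched.

Step 11
Reactants: 14 vinylcyclopropane aldehyde; 3 (E)-crotonaldehyde
Product: 15 key-step precursor: C6 bears C5H2OTBDPS and C7H2OCH2CH2CHO; C20 bears the E-CH=CH–CHO arm cis to C7; C21 bears the CH2CH2C(CH3)(OCH2CH2O) chain trans to the enal arm
Conditions: second-generation Hoveyda–Grubbs catalyst (5 mol %), 3 (5 equiv), CH2Cl2, 40 °C
Reagents that add atoms: crotonaldehyde (3), C/C=C/C=O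
Why: Olefin cross-metathesis of the vinylcyclopropane with excess crotonaldehyde installs C18 and C13 as the E-enal in one neutral step that tolerates the free aldehyde, so the sensitive dialdehyde is made immediately before use.

Step 12
Reactants: 15 cyclopropane bearing the E-enal and 3-oxopropyl ether arms
Product: 16 oxepane 1,5-dialdehyde, a 3-oxabicyclo[5.1.0]octane (C6, C7, O8, C9, C10, C19, C20 and C21) with the C11 formyl group on C10 and C18H2–C13HO on C19; H19 anti to H20, H10 cis to H19
Conditions: (S)-α,α-diphenylprolinol trimethylsilyl ether (20 mol %), PhCO2H (20 mol %), CH2Cl2 (0.01 M), 0 °C → rt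
Reagents that add atoms: none
Why: The secondary amine condenses reversibly with both formyl groups, turning the saturated C11 aldehyde into an E-enamine nucleophilic at C10 and the enal into an iminium ion electrophilic at C19 (a dienamine is out of reach because the γ-carbon C20 is a cyclopropane carbon), after which C10 attacks C19, the new C13 enamine is protonated at C18 and hydrolysis frees the catalyst. The closest known reaction type is the amine-catalysed intramolecular Michael addition of formyl-enals and formyl-enones that builds iridoid-type five- and six-membered rings, and the ring made here is one atom larger. The oxepane closes in the 7-exo-trig mode (C18=C19 lies outside the ring), and the entropic price of a seven-membered ring is lowered because the cis-disubstituted C6–C20 edge of the cyclopropane holds both arms on one face much as a Z-alkene would. C19 is controlled twice in the same sense: the vinylcyclopropane prefers its s-trans bisected rotamer (H19 anti to H20), which turns towards the C7 arm exactly the face that the CPh2(OSiMe3) group of the (S)-catalyst leaves open on the iminium ion, so substrate and catalyst are matched. C10 is set by the shielded enamine face but is epimerisable and becomes sp2 in step 13, so its configuration is of no consequence. The step needs ring closure to beat oligomerisation and loss of O8 from the enamine (retro-oxa-Michael), which high dilution, a weak acid co-catalyst, the absence of base and a temperature at or below ambient should secure.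

Step 13
Reactants: 16 oxepane 1,5-dialdehyde
Product: 18 tricyclic enol lactone (C13 lactone carbonyl; C10=C11 enol ether; C18H2; OTBDPS on C5; ketal at C24), via enol lactol 17 (not isolated)
Conditions: Ag2CO3 on Celite, toluene, 90 °C
Reagents that add atoms: none
Why: The 1,5-dialdehyde tautomerises through its C10=C11 enol to the cyclic enol hemiacetal 17, and the Fétizon oxidation dehydrogenates such lactols selectively under neutral conditions (the way iridoid lactols are turned into enol lactones), which drains the equilibrium, makes C10 sp2 and removes the risk of β-elimination of O8.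

Step 14
Reactants: 18 tricyclic enol lactone
Product: 20 C18-bromo enol lactone (either C18 epimer serves), via lithium enolate 19 (not isolated)
Conditions: LiN(SiMe3)2, THF, −78 °C; then NBS, −78 °C; cold aqueous quench
Reagents that add atoms: N-bromosuccinimide, O=C1CCC(=O)N1Br
Why: Kinetic deprotonation at C18 (the only acidic C–H, since C5 carries no ester and C24 is a ketal) followed by electrophilic bromination is a standard enolate α-halogenation, the temperature is held at −78 °C so that the enolate does not expel O12 to give a ketene, and both C18 epimers lead to the same samarium enolate later.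

Step 15
Reactants: 20 C18-bromo enol lactone ketal
Product: 21 C18-bromo enol lactone with the free C24 methyl ketone
Conditions: PPTS (cat.), acetone/H2O, 40 °C
Reagents that add atoms: water, O
Why: Mild acid-catalysed hydrolysis cleaves the dialkyl ketal much faster than it touches the enol lactone, the secondary bromide or the TBDPS ether.

Step 16
Reactants: 21 bromo keto lactone
Product: 23 tetracyclic β-hydroxy enol lactone (C18–C24 bond closed; H18 cis to H19; O26 cis to C13; OTBDPS on C5), via samarium enolate 22 (not isolated)
Conditions: SmI2 (2.5 equiv), THF, −78 °C, slow addition of 21 (final 0.005 M); cold pH 7 buffer quench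
Reagents that add atoms: none
Why: Samarium Reformatsky reaction, known for medium-ring carbocycles: two electron transfers from divalent samarium cleave C18–Br to the trivalent samarium enolate 22, which binds the C24 ketone oxygen and adds through a chelated Zimmerman–Traxler-type chair, the tether on C19 being able to deliver C24 only to the face of C18 that carries C20 (H18 cis to H19), while in the twist that the trans-fused cyclopropane imposes on the forming cycloheptane the ketone oxygen stays on samarium only with CH3 equatorial and C23 axial on the chelate, which places O26 cis to C13.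

Step 17
Reactants: 23 silylated tetracyclic hydroxy lactone
Product: 24 tetracyclic diol lactone (free C5H2OH and C24 OH)
Conditions: HF·pyridine, pyridine/THF, 0 °C → rt
Reagents that add atoms: none
Why: Fluoride cleavage of the silyl ether in a pyridine-buffered, non-basic medium avoids alkoxide formation at O26 and hence retro-aldol opening of the strained ring.

Step 18
Reactants: 24 tetracyclic diol lactone
Product: 25 tetracyclic lactol triol (C13 hemiacetal, anomers in equilibrium), used crude
Conditions: iBu2AlH (3.5 equiv), CH2Cl2, −78 °C; cold aqueous quench
Reagents that add atoms: none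
Why: Partial reduction of a lactone to the lactol with iBu2AlH at −78 °C, well known for enol lactones of the iridoid type, works here after two equivalents have been consumed by the hydroxyl groups, because the tetrahedral aluminium adduct persists until the cold quench.

Step 19
Reactants: 25 lactol triol
Product: 26 CNP0250836.2 (target)
Conditions: Ac2O, pyridine, CH2Cl2, 0 °C → rt
Reagents that add atoms: acetic anhydride, CC(=O)OC(C)=O
Why: Acetylation with Ac2O in pyridine esterifies the primary O4 and the anomeric O14 but not the hindered tertiary O26, and since the lactol anomers interconvert the acetate is fixed in the favoured arrangement, pseudo-axial (anomeric effect) and trans to C24 on the less hindered face, which sets C13.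

Compound list
1 | 5-hexen-2-one | CC(=O)CCC=C | starting material
2 | 2-(but-3-en-1-yl)-2-methyl-1,3-dioxolane | CC1(CCC=C)OCCO1 | intermediate
3 | (E)-crotonaldehyde | C/C=C/C=O | starting material
4 | (E)-5-(2-methyl-1,3-dioxolan-2-yl)pent-2-enal | O=C/C=C/CCC1(C)OCCO1 | intermediate
5 | diethyl bromomalonate | CCOC(=O)C(Br)C(=O)OCC | starting material
6 | diethyl (2R,3R)-2-formyl-3-[2-(2-methyl-1,3-dioxolan-2-yl)ethyl]cyclopropane-1,1-dicarboxylate | CCOC(=O)C1(C(=O)OCC)[C@H](C=O)[C@H]1CCC1(C)OCCO1 | intermediate
7 | trans-vinylcyclopropane diester | CCOC(=O)C1(C(=O)OCC)[C@H](C=C)[C@H]1CCC1(C)OCCO1 | intermediate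
8 | trans-vinylcyclopropane 1,1-dimethanol | OCC1(CO)[C@H](C=C)[C@H]1CCC1(C)OCCO1 | intermediate
9 | iodo ether with free C5 hydroxyl (C19 epimer expected from the s-trans rotamer) | OC[C@@]12CO[C@@H](CI)[C@@H]1[C@H]2CCC1(C)OCCO1 | intermediate
10 | TBDPS ether of the iodo ether | CC(C)(C)[Si](c1ccccc1)(c1ccccc1)OC[C@@]12CO[C@@H](CI)[C@@H]1[C@H]2CCC1(C)OCCO1 | intermediate
11 | mono-TBDPS vinylcyclopropane diol (free O8) | CC(C)(C)[Si](c1ccccc1)(c1ccccc1)OC[C@@]1(CO)[C@H](C=C)[C@H]1CCC1(C)OCCO1 | intermediate
12 | acrylonitrile | C=CC#N | starting material
13 | 2-cyanoethyl ether | CC(C)(C)[Si](c1ccccc1)(c1ccccc1)OC[C@@]1(COCCC#N)[C@H](C=C)[C@H]1CCC1(C)OCCO1 | intermediate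
14 | 3-oxopropyl ether, vinyl on C20 | CC(C)(C)[Si](c1ccccc1)(c1ccccc1)OC[C@@]1(COCCC=O)[C@H](C=C)[C@H]1CCC1(C)OCCO1 | intermediate
15 | key-step precursor (E-enal and 3-oxopropyl ether arms cis) | CC(C)(C)[Si](c1ccccc1)(c1ccccc1)OC[C@@]1(COCCC=O)[C@H](/C=C/C=O)[C@H]1CCC1(C)OCCO1 | intermediate
16 | oxepane 1,5-dialdehyde | CC(C)(C)[Si](c1ccccc1)(c1ccccc1)OC[C@@]12COC[C@@H](C=O)[C@@H](CC=O)[C@@H]1[C@H]2CCC1(C)OCCO1 | intermediate
17 | enol lactol (C13 anomers) | CC(C)(C)[Si](c1ccccc1)(c1ccccc1)OC[C@@]12COCC3=COC(O)C[C@H]3[C@@H]1[C@H]2CCC1(C)OCCO1 | intermediate
18 | tricyclic enol lactone | CC(C)(C)[Si](c1ccccc1)(c1ccccc1)OC[C@@]12COCC3=COC(=O)C[C@H]3[C@@H]1[C@H]2CCC1(C)OCCO1 | intermediate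
19 | lithium enolate of 18 | CC(C)(C)[Si](c1ccccc1)(c1ccccc1)OC[C@@]12COCC3=COC(O[Li])=C[C@H]3[C@@H]1[C@H]2CCC1(C)OCCO1 | intermediate
20 | C18-bromo enol lactone (C18 epimers) | CC(C)(C)[Si](c1ccccc1)(c1ccccc1)OC[C@@]12COCC3=COC(=O)C(Br)[C@H]3[C@@H]1[C@H]2CCC1(C)OCCO1 | intermediate
21 | C18-bromo enol lactone methyl ketone | CC(C)(C)[Si](c1ccccc1)(c1ccccc1)OC[C@@]12COCC3=COC(=O)C(Br)[C@H]3[C@@H]1[C@H]2CCC(C)=O | intermediate
22 | samarium enolate | CC(C)(C)[Si](c1ccccc1)(c1ccccc1)OC[C@@]12COCC3=COC(O[Sm](I)I)=C[C@H]3[C@@H]1[C@H]2CCC(C)=O | intermediate
23 | tetracyclic β-hydroxy enol lactone, O4 silylated | CC(C)(C)[Si](c1ccccc1)(c1ccccc1)OC[C@@]12COCC3=COC(=O)[C@@H]4[C@H]3[C@@H]1[C@H]2CC[C@]4(C)O | intermediate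
24 | tetracyclic diol lactone | OC[C@@]12COCC3=COC(=O)[C@@H]4[C@H]3[C@@H]1[C@H]2CC[C@]4(C)O | intermediate
25 | tetracyclic lactol triol (C13 anomers) | OC[C@@]12COCC3=COC(O)[C@@H]4[C@H]3[C@@H]1[C@H]2CC[C@]4(C)O | intermediate
26 | CNP0250836.2 | CC(=O)OC[C@@]12COCC3=CO[C@H](OC(C)=O)[C@@H]4[C@H]3[C@@H]1[C@H]2CC[C@]4(C)O | target

Total step count: 19. Longest linear sequence: 19 steps (from 1).

Steps most likely to fail

**Step 12.** Closure of a seven-membered ring may be too slow. Intermolecular Michael or aldol oligomerisation, β-elimination of O8 from the enamine, or erosion of facial selectivity at C19 could then take over.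

The fallback sets out from 15 and replaces enamine formation by a preformed nucleophile. TBSOTf and Et3N in CH2Cl2 at −78 °C should silylate only the saturated aldehyde, because the enal has no enolisable γ-hydrogen. This gives the Z-silyl enol ether F1. F1 is then cyclised in wet CH2Cl2 with the benzoic acid salt of the same (S)-prolinol silyl ether. This is an organocatalytic Mukaiyama–Michael addition: only the enal needs the catalyst (as its iminium ion) and no enamine able to expel O8 is ever present. Loss of the silyl group to water returns the route at 16.

**Step 16.** The strain of the trans-fused bicyclo[5.1.0]octane may slow the carbonyl addition. The enolate could then be merely protonated (net debromination), the adduct could revert by retro-aldol cleavage, or facial selectivity at C24 could be poor.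

The fallback sets out from 18 and makes the same bond with a stronger electrophile and a product that cannot revert.
- LiN(SiMe3)2 and TBSCl (THF, −78 °C) give the silyl ketene acetal F2.
- TiCl4 in CH2Cl2 at −78 °C ionises the dioxolane to the C24 oxocarbenium ion, which C18 attacks (Mukaiyama aldol-type reaction of a ketal). This gives the 2-hydroxyethyl ether F3.
- I2, PPh3 and imidazole convert F3 into the 2-iodoethyl ether F4.
- Zn in aqueous EtOH expels ethene and frees O26, rejoining the route at 23.

**Step 14.** The enolate of an enol lactone may fragment to a ketene, NBS may attack the C10=C11 enol ether, or bromination may go too far.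

The fallback sets out from 16 and moves the halogenation to the aldehyde level. NBS and a catalytic amount of the (S)-prolinol silyl ether at low temperature (enamine-catalysed α-bromination of aldehydes) should brominate C18 only. The α-branched C11 aldehyde forms an enamine far less readily. The bromo aldehyde folds to the bromo enol lactol F5, which Dess–Martin periodinane oxidises to 20.

Further compounds
F1 | step 12 | Z-tert-butyldimethylsilyl enol ether of the C11 aldehyde of 15 | CC(C)(C)[Si](c1ccccc1)(c1ccccc1)OC[C@@]1(COC/C=C\O[Si](C)(C)C(C)(C)C)[C@H](/C=C/C=O)[C@H]1CCC1(C)OCCO1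
F2 | step 16 | tert-butyldimethylsilyl ketene acetal of 18 | CC(C)(C)[Si](c1ccccc1)(c1ccccc1)OC[C@@]12COCC3=COC(O[Si](C)(C)C(C)(C)C)=C[C@H]3[C@@H]1[C@H]2CCC1(C)OCCO1
F3 | step 16 | tetracyclic enol lactone with O26 as 2-hydroxyethyl ether | CC(C)(C)[Si](c1ccccc1)(c1ccccc1)OC[C@@]12COCC3=COC(=O)[C@@H]4[C@H]3[C@@H]1[C@H]2CC[C@]4(C)OCCO
F4 | step 16 | tetracyclic enol lactone with O26 as 2-iodoethyl ether | CC(C)(C)[Si](c1ccccc1)(c1ccccc1)OC[C@@]12COCC3=COC(=O)[C@@H]4[C@H]3[C@@H]1[C@H]2CC[C@]4(C)OCCI
F5 | step 14 | C18-bromo enol lactol (C13 and C18 epimers) | CC(C)(C)[Si](c1ccccc1)(c1ccccc1)OC[C@@]12COCC3=COC(O)C(Br)[C@H]3[C@@H]1[C@H]2CCC1(C)OCCO1
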